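**Retrosynthetic overview**
- Target ⇐ Lewis-acid isomerisation of a 4α,15-epoxy 14-aldehyde: the C4–O bond and the bridging dihydropyran form last and free the 15-OH.
- That aldehyde ⇐ the Δ9-14-enal, by γ-hydroxylation then inversion at C8, and epoxidation, reductive opening and acetylation at C9.
- The enal ⇐ the 4α,15-epoxide, by a photochemical singlet-oxygen ene reaction that makes the C14–O bond of the future bridge.
- The epoxide ⇐ dehydrocostus lactone, which supplies the 5-7-5 skeleton and C1, C5, C6, C7; the acyl stereocentre is bought as (R)-2-methylbutanoic acid. Ring order: carbocycles and lactone are bought, the oxa-bridge is built last.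

Assumption: dehydrocostus lactone (bulk lactone of costus root oil) and (R)-2-methylbutanoic acid are bought, its cyclopentylidene C4=C15 alkene is taken to react with electrophilic oxidants before the cycloheptylidene C10=C14 alkene, and guaiane numbering with α/β descriptors is used (all compounds keep 1αH,5αH,6βH,7αH).

Step 1
Reactants: 1 dehydrocostus lactone
Product: 2 mono-epoxide 4α,15-epoxyguaia-10(14),11(13)-dien-12,6-olide
Conditions: DMDO (1.0 equiv), acetone/CH2Cl2, −40 °C
Reagents that add atoms: dimethyldioxirane, CC1(C)OO1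
Why: Dioxirane epoxidation (electrophilic oxygen transfer) should take the cyclopentylidene alkene, whose ring carbon goes towards sp3 more easily than that of the seven-membered ring, leave the electron-poor methylene lactone alone, and attack the α-face away from the β-fused seven-membered ring (control by C1/C5), which puts the oxirane oxygen α at C4.

Step 2
Reactants: 2 mono-epoxide 4α,15-epoxyguaia-10(14),11(13)-dien-12,6-olide
Product: 4 enal 4α,15-epoxy-14-oxoguaia-9,11(13)-dien-12,6-olide, via allylic hydroperoxide 3 (not isolated)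
Conditions: O2, TPP (0.5 mol %), white LEDs, Ac2O, pyridine, DMAP (cat.), CH2Cl2, 0 °C
Reagents that add atoms: dioxygen, O=O
Why: Schenck ene reaction in which photosensitised singlet oxygen bonds to the terminal C14 and takes the pseudo-axial allylic H-9 (the tertiary H-1 lies in the alkene plane and is not available), followed by in-situ Kornblum–DeLaMare-type dehydration of the primary hydroperoxide to the enal; this photochemical step makes the C14–O bond of the later ether bridge and sets no stereocentre.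

Step 3
Reactants: 4 enal 4α,15-epoxy-14-oxoguaia-9,11(13)-dien-12,6-olide
Product: 6 hydroxy enal 4α,15-epoxy-8α-hydroxy-14-oxoguaia-9,11(13)-dien-12,6-olide, via silyl dienol ether 5 (not isolated)
Conditions: LiN(SiMe3)2, Me3SiCl, THF, −78 °C; then DMDO, acetone, −78 °C; then citric acid, aq. THF, 0 °C
Reagents that add atoms: dimethyldioxirane, CC1(C)OO1
Why: Vinylogous Rubottom oxidation in which γ-deprotonation at C8 gives the linear silyl dienol ether, DMDO oxidises its terminal C8=C9 bond from the α-face (anti to the β-oriented C7–C11 bond of the lactone), and ring opening with desilylation returns the enal carrying an 8α-hydroxyl.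

Step 4
Reactants: 6 hydroxy enal 4α,15-epoxy-8α-hydroxy-14-oxoguaia-9,11(13)-dien-12,6-olide; 7 (R)-2-methylbutanoic acid
Product: 8 ester enal 4α,15-epoxy-8β-[(2R)-2-methylbutanoyloxy]-14-oxoguaia-9,11(13)-dien-12,6-olide
Conditions: PPh3, DIAD, THF, 0 °C to rt
Reagents that add atoms: none
Why: Mitsunobu esterification with SN2 inversion at the allylic C8 carbinol turns the 8α-alcohol into the 8β-ester and brings in the bought (R)-acid stereocentre unchanged.

Step 5
Reactants: 8 ester enal 4α,15-epoxy-8β-[(2R)-2-methylbutanoyloxy]-14-oxoguaia-9,11(13)-dien-12,6-olide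
Product: 9 epoxy aldehyde 4α,15:9α,10α-diepoxy-8β-[(2R)-2-methylbutanoyloxy]-14-oxoguai-11(13)-en-12,6-olide
Conditions: tBuOOH, DBU, CH2Cl2, 0 °C
Reagents that add atoms: tert-butyl hydroperoxide, CC(C)(C)OO
Why: Weitz–Scheffer nucleophilic epoxidation in which the peroxide anion adds to C9 of the enal anti to the 8β-ester (α-face) and the enolate closes the oxirane on the same face, setting the C9–O bond α, while the less electrophilic methylene lactone is left.

Step 6
Reactants: 9 epoxy aldehyde 4α,15:9α,10α-diepoxy-8β-[(2R)-2-methylbutanoyloxy]-14-oxoguai-11(13)-en-12,6-olide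
Product: 11 acetoxy aldehyde 9α-acetoxy-4α,15-epoxy-8β-[(2R)-2-methylbutanoyloxy]-14-oxo-10αH-guai-11(13)-en-12,6-olide, via aldol 10 (not isolated)
Conditions: SmI2 (2.2 equiv), THF/MeOH, −90 °C; then Ac2O, pyridine, DMAP (cat.), CH2Cl2, −20 °C
Reagents that add atoms: acetic anhydride, CC(=O)OC(C)=O
Why: SmI2 reductive opening of the α,β-epoxy aldehyde cleaves only the C10–O bond next to the carbonyl (retention at C9, isolated oxirane untouched) and the aldol is acetylated cold before it can eliminate; C10 is epimerisable and is drawn as the 10β-formyl epimer that the next step needs.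

Step 7
Reactants: 11 acetoxy aldehyde 9α-acetoxy-4α,15-epoxy-8β-[(2R)-2-methylbutanoyloxy]-14-oxo-10αH-guai-11(13)-en-12,6-olide
Product: 12 target 9α-acetoxy-4β,14-epoxy-15-hydroxy-8β-[(2R)-2-methylbutanoyloxy]guaia-10(14),11(13)-dien-12,6-olide
Conditions: Sc(OTf)3 (5 mol %), 2,6-di-tert-butyl-4-methylpyridine (10 mol %), 4 Å MS, CH2Cl2, −40 to 0 °C
Reagents that add atoms: none
Why: Proposed new method: Sc(OTf)3 activates the 2,2-disubstituted oxirane and the formyl oxygen of the 10β-CHO group opens it 6-exo and anti at the tertiary C4 (inversion, so O is β and C15 is α), and because the freed C15 oxygen cannot reach the bridged oxocarbenium ion to close a ketal (that would need a second diaxial bridge at C4), the ion instead loses H-10 to give the 2-oxabicyclo[3.2.1]oct-3-ene enol ether and the free 15-hydroxyl; the closest known chemistry is the acid-catalysed epoxy-ketone to bicyclic-ketal cyclisation (carbonyl-oxygen epoxide opening) combined with Gassman-type deprotonation of an oxocarbenium ion to an enol ether.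

**Compound list**
1 | dehydrocostus lactone, (1αH,5αH,6βH,7αH)-guaia-4(15),10(14),11(13)-trien-12,6-olide | C=C1C(=O)O[C@H]2[C@H]1CCC(=C)[C@@H]3CCC(=C)[C@H]23 | starting material
2 | 4α,15-epoxyguaia-10(14),11(13)-dien-12,6-olide (oxirane O on the α-face) | C=C1C(=O)O[C@H]2[C@H]1CCC(=C)[C@@H]3CC[C@]4(CO4)[C@H]23 | intermediate
3 | 4α,15-epoxy-14-hydroperoxyguaia-9,11(13)-dien-12,6-olide | C=C1C(=O)O[C@H]2[C@H]1CC=C(COO)[C@@H]3CC[C@]4(CO4)[C@H]23 | intermediate
4 | 4α,15-epoxy-14-oxoguaia-9,11(13)-dien-12,6-olide | C=C1C(=O)O[C@H]2[C@H]1CC=C(C=O)[C@@H]3CC[C@]4(CO4)[C@H]23 | intermediate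
5 | 4α,15-epoxy-14-(trimethylsilyloxy)guaia-8,10(14),11(13)-trien-12,6-olide (C10=C14 geometry not defined) | C=C1C(=O)O[C@H]2[C@H]1C=CC(=CO[Si](C)(C)C)[C@@H]3CC[C@]4(CO4)[C@H]23 | intermediate
6 | 4α,15-epoxy-8α-hydroxy-14-oxoguaia-9,11(13)-dien-12,6-olide | C=C1C(=O)O[C@H]2[C@H]1[C@@H](O)C=C(C=O)[C@@H]3CC[C@]4(CO4)[C@H]23 | intermediate
7 | (R)-2-methylbutanoic acid | CC[C@@H](C)C(=O)O | starting material
8 | 4α,15-epoxy-8β-[(2R)-2-methylbutanoyloxy]-14-oxoguaia-9,11(13)-dien-12,6-olide | C=C1C(=O)O[C@H]2[C@H]1[C@H](OC(=O)[C@H](C)CC)C=C(C=O)[C@@H]3CC[C@]4(CO4)[C@H]23 | intermediate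
9 | 4α,15:9α,10α-diepoxy-8β-[(2R)-2-methylbutanoyloxy]-14-oxoguai-11(13)-en-12,6-olide | C=C1C(=O)O[C@H]2[C@H]1[C@H](OC(=O)[C@H](C)CC)[C@H]4O[C@@]4(C=O)[C@@H]3CC[C@]5(CO5)[C@H]23 | intermediate
10 | 4α,15-epoxy-9α-hydroxy-8β-[(2R)-2-methylbutanoyloxy]-14-oxo-10αH-guai-11(13)-en-12,6-olide | C=C1C(=O)O[C@H]2[C@H]1[C@H](OC(=O)[C@H](C)CC)[C@@H](O)[C@H](C=O)[C@@H]3CC[C@]4(CO4)[C@H]23 | intermediate
11 | 9α-acetoxy-4α,15-epoxy-8β-[(2R)-2-methylbutanoyloxy]-14-oxo-10αH-guai-11(13)-en-12,6-olide | C=C1C(=O)O[C@H]2[C@H]1[C@H](OC(=O)[C@H](C)CC)[C@@H](OC(C)=O)[C@H](C=O)[C@@H]3CC[C@]4(CO4)[C@H]23 | intermediate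
12 | CNP0013863.3, 9α-acetoxy-4β,14-epoxy-15-hydroxy-8β-[(2R)-2-methylbutanoyloxy]guaia-10(14),11(13)-dien-12,6-olide | C=C1C(=O)O[C@H]2[C@H]1[C@H](OC(=O)[C@H](C)CC)[C@@H](OC(C)=O)C1=CO[C@@]3(CO)CC[C@@H]1[C@@H]23 | target

**Step count and risks**
Total steps: 7. Longest linear sequence: 7 (from 1; the route is fully linear and 7 enters in step 4).

The three steps most likely to fail:

- Step 1 (choice between the two exocyclic alkenes; the wrong mono-epoxide or the bis-epoxide may form).

- Step 4 (SN2 at the hindered allylic C8 from the β-face; elimination may compete). Fallback, from 4 back to 8: the silyl dienol ether 5 is made as in step 3 and treated with NBS (THF, −78 °C), which brominates the γ-carbon from the α-face to give the bromo enal 8α-bromo-4α,15-epoxy-14-oxoguaia-9,11(13)-dien-12,6-olide F1. The far more reactive allylic bromide is then displaced with inversion by 7 in the presence of Cs2CO3 (DMF, rt) to give 8.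

- Step 7 (the new isomerisation; a hydride shift of the oxirane to the 15-aldehyde or Lewis-acid ionisation of the allylic 9-acetate in the product could intervene). Fallback with known reactions, from 11 back to 12:
  - Dilute HClO4 in THF/H2O hydrolyses the oxirane at the tertiary carbon with lactol closure to the bridged lactol 9α-acetoxy-4β,14-epoxy-14,15-dihydroxy-8β-[(2R)-2-methylbutanoyloxy]-10αH-guai-11(13)-en-12,6-olide F2.
  - TBSCl and imidazole protect the primary alcohol to give the 15-O-TBS lactol F3.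
  - MsCl and Et3N dehydrate the lactol in the way glycals are made from lactols, giving the 15-O-TBS ether of the target F4.
  - HF·pyridine removes the silyl group to give 12.

**Further compounds**
F1 | step 4 | 8α-bromo-4α,15-epoxy-14-oxoguaia-9,11(13)-dien-12,6-olide | C=C1C(=O)O[C@H]2[C@H]1[C@@H](Br)C=C(C=O)[C@@H]3CC[C@]4(CO4)[C@H]23
F2 | step 7 | 9α-acetoxy-4β,14-epoxy-14,15-dihydroxy-8β-[(2R)-2-methylbutanoyloxy]-10αH-guai-11(13)-en-12,6-olide (one lactol anomer drawn) | C=C1C(=O)O[C@H]2[C@H]1[C@H](OC(=O)[C@H](C)CC)[C@@H](OC(C)=O)[C@@H]1[C@@H](O)O[C@@]3(CO)CC[C@@H]1[C@@H]23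
F3 | step 7 | 15-O-tert-butyldimethylsilyl ether of F2 | C=C1C(=O)O[C@H]2[C@H]1[C@H](OC(=O)[C@H](C)CC)[C@@H](OC(C)=O)[C@@H]1[C@@H](O)O[C@@]3(CO[Si](C)(C)C(C)(C)C)CC[C@@H]1[C@@H]23
F4 | step 7 | 15-O-tert-butyldimethylsilyl ether of 12 | C=C1C(=O)O[C@H]2[C@H]1[C@H](OC(=O)[C@H](C)CC)[C@@H](OC(C)=O)C1=CO[C@@]3(CO[Si](C)(C)C(C)(C)C)CC[C@@H]1[C@@H]23
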